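Retrosynthesis: the last C–C bond made is the acyl–C3 bond of the pyranone, by crossed Claisen-type C-acylation of the (R)-β-keto-δ-lactone with the complete side-chain acid.
The E-alkene next to the quaternary carbinol comes from a Julia–Kocienski olefination of a formyl diol ester with a tetrazolyl sulfone that carries the 1,1-disubstituted alkene (made by Negishi coupling).
Key bond: quaternary carbinol carbon to secondary carbinol carbon, by an intermolecular Evans glycolate syn-aldol of a chiral glycolate imide with (S)-2-methylbutanal; the quaternary centre is then set by alkylating the derived dioxolane ester enolate anti to the sec-butyl group.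
The lactone comes from a Claisen condensation of methyl (R)-3-hydroxybutanoate with the enolate of tert-butyl acetate, then lactonisation.
Ring order: the dihydropyranone (the only ring of the target) is closed first, in fragment synthesis; a temporary dioxolane ring is made and opened on the way; no other ring is formed.

Assumption: the 3-acyl-4-hydroxypyran-2-one drawn and its pyran-2,4-dione tautomers are one compound; 3-bromobut-3-en-1-ol, the (3-ethoxy-3-oxopropyl)zinc bromide solution and benzyl chloromethyl ether are bought.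

Step 1
Reactants: 1 methyl (3R)-3-hydroxybutanoate; 2 tert-butyl acetate
Product: 4 tert-butyl (5R)-5-hydroxy-3-oxohexanoate, via lithium enolate of tert-butyl acetate 3 (not isolated)
Conditions: 2 (3.5 equiv), LiN(iPr)2 (3.5 equiv), THF, −78 °C; then 1, −78 to −20 °C; aq. NH4Cl
Reagents that add atoms: none
Why: Crossed Claisen condensation in which the preformed enolate, used in excess because the free hydroxyl consumes one equivalent, acylates on the methyl ester, while the stereocentre comes unchanged from 1.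

Step 2
Reactants: 4 tert-butyl (5R)-5-hydroxy-3-oxohexanoate
Product: 5 (6R)-4-hydroxy-6-methyl-5,6-dihydro-2H-pyran-2-one
Conditions: CF3CO2H, CH2Cl2, rt
Reagents that add atoms: none
Why: Acid cleavage of the tert-butyl ester and δ-lactonisation close the six-membered ring without touching the stereocentre, which becomes C6.

Step 3
Reactants: 6 3-bromobut-3-en-1-ol
Product: 7 [(3-bromobut-3-en-1-yl)oxy](tert-butyl)dimethylsilane
Conditions: tBuMe2SiCl, imidazole, DMF, rt
Reagents that add atoms: tert-butyl(chloro)dimethylsilane, CC(C)(C)[Si](C)(C)Cl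
Why: Standard silylation of the primary alcohol, so that the free hydroxyl cannot quench the organozinc reagent of the next step.

Step 4
Reactants: 7 [(3-bromobut-3-en-1-yl)oxy](tert-butyl)dimethylsilane; 8 (3-ethoxy-3-oxopropyl)zinc bromide
Product: 9 ethyl 6-[(tert-butyldimethylsilyl)oxy]-4-methylidenehexanoate
Conditions: Pd(PPh3)4 (5 mol %), THF, 50 °C
Reagents that add atoms: none
Why: Negishi cross-coupling of the 2-bromoalkene with the ester-tolerant alkylzinc reagent fixes the 1,1-disubstituted alkene in place with no positional isomerisation.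

Step 5
Reactants: 9 ethyl 6-[(tert-butyldimethylsilyl)oxy]-4-methylidenehexanoate
Product: 10 ethyl 6-hydroxy-4-methylidenehexanoate
Conditions: pyridinium p-toluenesulfonate (0.1 equiv), EtOH, 50 °C
Reagents that add atoms: none
Why: Mild acid-catalysed solvolysis of the primary silyl ether in ethanol leaves the ethyl ester and the alkene untouched.

Step 6
Reactants: 10 ethyl 6-hydroxy-4-methylidenehexanoate
Product: 11 ethyl 4-methylidene-6-[(1-phenyl-1H-tetrazol-5-yl)sulfanyl]hexanoate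
Conditions: 1-phenyl-1H-tetrazole-5-thiol, PPh3, diisopropyl azodicarboxylate, THF, 0 °C to rt
Reagents that add atoms: 1-phenyl-1H-tetrazole-5-thiol, Sc1nnnn1-c1ccccc1
Why: Mitsunobu thioetherification of an unhindered primary alcohol with the acidic heteroaryl thiol proceeds by clean SN2 displacement.

Step 7
Reactants: 11 ethyl 4-methylidene-6-[(1-phenyl-1H-tetrazol-5-yl)sulfanyl]hexanoate
Product: 12 ethyl 4-methylidene-6-[(1-phenyl-1H-tetrazol-5-yl)sulfonyl]hexanoate
Conditions: (NH4)6Mo7O24·4H2O (10 mol %), 30% H2O2, EtOH, 0 °C to rt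
Reagents that add atoms: hydrogen peroxide, OO
Why: Molybdate-catalysed sulfide-to-sulfone oxidation is much faster than epoxidation of an unactivated 1,1-disubstituted alkene and gives the Julia–Kocienski partner.

Step 8
Reactants: 13 (2S)-2-methylbutan-1-ol
Product: 14 (2S)-2-methylbutanal
Conditions: 2,2,6,6-tetramethylpiperidin-1-oxyl (1 mol %), KBr (10 mol %), NaOCl (1.1 equiv), NaHCO3, CH2Cl2/H2O, 0 °C; dried solution used at once
Reagents that add atoms: none
Why: Anelli (oxoammonium) oxidation stops at the aldehyde in a buffered two-phase system at 0 °C, under which the α-stereocentre is not epimerised.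

Step 9
Reactants: 15 (4R)-4-benzyl-1,3-oxazolidin-2-one; 16 (benzyloxy)acetyl chloride
Product: 18 (4R)-4-benzyl-3-[(benzyloxy)acetyl]-1,3-oxazolidin-2-one, via N-lithio oxazolidinone 17 (not isolated)
Conditions: n-BuLi, THF, −78 °C; then 16, −78 to 0 °C
Reagents that add atoms: none
Why: N-Acylation of the lithiated auxiliary by the acid chloride gives the glycolate imide without touching the auxiliary stereocentre.

Step 10
Reactants: 18 (4R)-4-benzyl-3-[(benzyloxy)acetyl]-1,3-oxazolidin-2-one; 14 (2S)-2-methylbutanal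
Product: 20 (4R)-4-benzyl-3-[(2R,3S,4S)-2-(benzyloxy)-3-hydroxy-4-methylhexanoyl]-1,3-oxazolidin-2-one, via dibutylboron Z-enolate 19 (not isolated)
Conditions: Bu2BOTf (1.1 equiv), Et3N (1.3 equiv), CH2Cl2, −78 to 0 °C; then 14, −78 to 0 °C; pH 7 buffer, MeOH, 30% H2O2, 0 °C
Reagents that add atoms: none
Why: Evans syn-aldol reaction in which the Z-boron enolate reacts through a closed Zimmerman–Traxler chair on the face away from the benzyl group, so the (R)-auxiliary sets 3S (and 2R) under reagent control, while 4S is carried in from 14.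

Step 11
Reactants: 20 (4R)-4-benzyl-3-[(2R,3S,4S)-2-(benzyloxy)-3-hydroxy-4-methylhexanoyl]-1,3-oxazolidin-2-one
Product: 21 2-(trimethylsilyl)ethyl (2R,3S,4S)-2-(benzyloxy)-3-hydroxy-4-methylhexanoate
Conditions: Me3SiCH2CH2OH (3 equiv), n-BuLi (2.5 equiv), THF, −20 to 0 °C; aq. NH4Cl
Reagents that add atoms: 2-(trimethylsilyl)ethanol, C[Si](C)(C)CCO
Why: Transesterification by the lithium alkoxide at the exocyclic imide carbonyl releases the auxiliary and installs a fluoride-labile ester; C2, which could epimerise here, is planarised in step 14 anyway.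

Step 12
Reactants: 21 2-(trimethylsilyl)ethyl (2R,3S,4S)-2-(benzyloxy)-3-hydroxy-4-methylhexanoate
Product: 22 2-(trimethylsilyl)ethyl (2R,3S,4S)-2,3-dihydroxy-4-methylhexanoate
Conditions: H2 (1 atm), Pd/C (10% Pd on carbon), EtOAc, rt
Reagents that add atoms: none
Why: Hydrogenolysis of the benzyl ether is clean here because the molecule holds no alkene and the silylethyl ester is inert to it.

Step 13
Reactants: 22 2-(trimethylsilyl)ethyl (2R,3S,4S)-2,3-dihydroxy-4-methylhexanoate
Product: 23 2-(trimethylsilyl)ethyl (4R,5S)-5-[(2S)-butan-2-yl]-2,2-dimethyl-1,3-dioxolane-4-carboxylate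
Conditions: 2,2-dimethoxypropane, pyridinium p-toluenesulfonate (cat.), CH2Cl2, rt
Reagents that add atoms: 2,2-dimethoxypropane, COC(C)(C)OC
Why: Acid-catalysed transketalisation ties the two oxygens into a dioxolane ring, so that the carbinol centre next to the ester can control the face of the ester enolate.

Step 14
Reactants: 23 2-(trimethylsilyl)ethyl (4R,5S)-5-[(2S)-butan-2-yl]-2,2-dimethyl-1,3-dioxolane-4-carboxylate
Product: 25 2-(trimethylsilyl)ethyl (4S,5S)-4-[(benzyloxy)methyl]-5-[(2S)-butan-2-yl]-2,2-dimethyl-1,3-dioxolane-4-carboxylate, via lithium ester enolate 24 (not isolated)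
Conditions: LiN(iPr)2 (1.3 equiv), THF, −78 °C; then BnOCH2Cl (2 equiv), DMPU, −78 to −40 °C; aq. NH4Cl
Reagents that add atoms: benzyl chloromethyl ether, ClCOCc1ccccc1
Why: Enolate alkylation in which the exocyclic ester enolate (its ring β-oxygen is held out of alignment, so β-elimination is slow at −78 °C) is attacked by the reactive α-chloro ether on the ring face opposite the sec-butyl group, placing CH2OBn trans to it and setting the quaternary centre (4S in the dioxolane, 2S in the chain).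

Step 15
Reactants: 25 2-(trimethylsilyl)ethyl (4S,5S)-4-[(benzyloxy)methyl]-5-[(2S)-butan-2-yl]-2,2-dimethyl-1,3-dioxolane-4-carboxylate
Product: 26 2-(trimethylsilyl)ethyl (2S,3S,4S)-2-[(benzyloxy)methyl]-2,3-dihydroxy-4-methylhexanoate
Conditions: 2 M aq. HCl/THF (1:2), 45 °C
Reagents that add atoms: none
Why: Acid hydrolysis of the ketal is done at this stage because no acid-sensitive alkene is present yet and the benzyl ether and silylethyl ester tolerate it.

Step 16
Reactants: 26 2-(trimethylsilyl)ethyl (2S,3S,4S)-2-[(benzyloxy)methyl]-2,3-dihydroxy-4-methylhexanoate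
Product: 27 2-(trimethylsilyl)ethyl (2S,3S,4S)-2-[(benzyloxy)methyl]-4-methyl-2,3-bis[(triethylsilyl)oxy]hexanoate
Conditions: Et3SiOTf (3 equiv), 2,6-lutidine (5 equiv), CH2Cl2, 0 °C to rt
Reagents that add atoms: triethylsilyl trifluoromethanesulfonate, CC[Si](CC)(CC)OS(=O)(=O)C(F)(F)F
Why: Silylation with the silyl triflate and a hindered pyridine base caps both the secondary and the hindered tertiary hydroxyl as ethers that later leave with fluoride together with the ester.

Step 17
Reactants: 27 2-(trimethylsilyl)ethyl (2S,3S,4S)-2-[(benzyloxy)methyl]-4-methyl-2,3-bis[(triethylsilyl)oxy]hexanoate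
Product: 28 2-(trimethylsilyl)ethyl (2S,3S,4S)-2-(hydroxymethyl)-4-methyl-2,3-bis[(triethylsilyl)oxy]hexanoate
Conditions: H2 (1 atm), Pd(OH)2/C, EtOAc, rt
Reagents that add atoms: none
Why: Hydrogenolysis frees the primary alcohol before any alkene enters the molecule, and the aprotic solvent avoids solvolysis of the silyl ethers.

Step 18
Reactants: 28 2-(trimethylsilyl)ethyl (2S,3S,4S)-2-(hydroxymethyl)-4-methyl-2,3-bis[(triethylsilyl)oxy]hexanoate
Product: 29 2-(trimethylsilyl)ethyl (2R,3S,4S)-2-formyl-4-methyl-2,3-bis[(triethylsilyl)oxy]hexanoate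
Conditions: Dess–Martin periodinane, NaHCO3, CH2Cl2, 0 °C to rt
Reagents that add atoms: none
Why: Dess–Martin oxidation under buffered, non-basic conditions gives a non-enolisable aldehyde (the descriptor at C2 changes only through CIP ranking).

Step 19
Reactants: 29 2-(trimethylsilyl)ethyl (2R,3S,4S)-2-formyl-4-methyl-2,3-bis[(triethylsilyl)oxy]hexanoate; 12 ethyl 4-methylidene-6-[(1-phenyl-1H-tetrazol-5-yl)sulfonyl]hexanoate
Product: 31 9-ethyl 1-[2-(trimethylsilyl)ethyl] (2S,3E)-6-methylidene-2-[(1S,2S)-2-methyl-1-(triethylsilyloxy)butyl]-2-(triethylsilyloxy)non-3-enedioate, via potassium sulfonyl carbanion 30 (not isolated)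
Conditions: KN(SiMe3)2 (1.2 equiv) added to 12 + 29 in DME, −65 °C to rt; aq. NH4Cl
Reagents that add atoms: none
Why: Julia–Kocienski olefination run in Barbier mode, so that the carbanion is trapped by the aldehyde before it can attack its own ester, and in which the potassium/DME addition–Smiles rearrangement–elimination sequence on a hindered aldehyde gives the E-alkene.

Step 20
Reactants: 31 9-ethyl 1-[2-(trimethylsilyl)ethyl] (2S,3E)-6-methylidene-2-[(1S,2S)-2-methyl-1-(triethylsilyloxy)butyl]-2-(triethylsilyloxy)non-3-enedioate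
Product: 32 (6E,8S)-4-methylidene-8-[(1S,2S)-2-methyl-1-(triethylsilyloxy)butyl]-9-oxo-8-(triethylsilyloxy)-9-[2-(trimethylsilyl)ethoxy]non-6-enoic acid
Conditions: LiOH·H2O (2 equiv), THF/H2O (3:1), 0 °C to rt; then 0.5 M HCl to pH 4
Reagents that add atoms: lithium hydroxide, [Li+].[OH-]
Why: Saponification is selective for the unhindered chain ethyl ester, because the other ester sits on a fully substituted carbon flanked by two silyloxy groups.

Step 21
Reactants: 32 (6E,8S)-4-methylidene-8-[(1S,2S)-2-methyl-1-(triethylsilyloxy)butyl]-9-oxo-8-(triethylsilyloxy)-9-[2-(trimethylsilyl)ethoxy]non-6-enoic acid; 5 (6R)-4-hydroxy-6-methyl-5,6-dihydro-2H-pyran-2-one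
Product: 34 2-(trimethylsilyl)ethyl (2S,3E)-9-[(6R)-4-hydroxy-6-methyl-2-oxo-5,6-dihydro-2H-pyran-3-yl]-6-methylidene-2-[(1S,2S)-2-methyl-1-(triethylsilyloxy)butyl]-9-oxo-2-(triethylsilyloxy)non-3-enoate, via O-acyl enol ester 33 (not isolated)
Conditions: N,N'-dicyclohexylcarbodiimide (1.2 equiv), 4-(dimethylamino)pyridine (1.5 equiv), CH2Cl2, 0 °C to rt, 24 h
Reagents that add atoms: none
Why: Carbodiimide activation gives the enol ester, which 4-(dimethylamino)pyridine converts through an acylpyridinium/lactone-enolate pair into the hydrogen-bonded 3-acyl product (O-to-C acyl transfer, a crossed Claisen-type C-acylation) without touching any stereocentre.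

Step 22
Reactants: 34 2-(trimethylsilyl)ethyl (2S,3E)-9-[(6R)-4-hydroxy-6-methyl-2-oxo-5,6-dihydro-2H-pyran-3-yl]-6-methylidene-2-[(1S,2S)-2-methyl-1-(triethylsilyloxy)butyl]-9-oxo-2-(triethylsilyloxy)non-3-enoate
Product: 35 (2S,3E)-2-hydroxy-2-[(1S,2S)-1-hydroxy-2-methylbutyl]-9-[(6R)-4-hydroxy-6-methyl-2-oxo-5,6-dihydro-2H-pyran-3-yl]-6-methylidene-9-oxonon-3-enoic acid
Conditions: Bu4NF (5 equiv), THF, 0 °C to rt; then 0.5 M HCl to pH 3
Reagents that add atoms: none
Why: Fluoride-mediated global deprotection cleaves both triethylsilyl ethers and fragments the silylethyl ester (β-elimination to ethene) in one acid-free operation that the skipped diene and the acylpyranone tolerate.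

Compound list
1 | methyl (3R)-3-hydroxybutanoate | C[C@@H](O)CC(=O)OC | starting material
2 | tert-butyl acetate | CC(=O)OC(C)(C)C | starting material
3 | lithium 1-(tert-butoxy)ethen-1-olate (lithium enolate of 2) | [Li+].[O-]C(=C)OC(C)(C)C | intermediate
4 | tert-butyl (5R)-5-hydroxy-3-oxohexanoate | C[C@@H](O)CC(=O)CC(=O)OC(C)(C)C | intermediate
5 | (6R)-4-hydroxy-6-methyl-5,6-dihydro-2H-pyran-2-one | C[C@@H]1CC(O)=CC(=O)O1 | intermediate
6 | 3-bromobut-3-en-1-ol | C=C(Br)CCO | starting material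
7 | [(3-bromobut-3-en-1-yl)oxy](tert-butyl)dimethylsilane | C=C(Br)CCO[Si](C)(C)C(C)(C)C | intermediate
8 | (3-ethoxy-3-oxopropyl)zinc bromide | CCOC(=O)CC[Zn]Br | starting material
9 | ethyl 6-[(tert-butyldimethylsilyl)oxy]-4-methylidenehexanoate | CCOC(=O)CCC(=C)CCO[Si](C)(C)C(C)(C)C | intermediate
10 | ethyl 6-hydroxy-4-methylidenehexanoate | CCOC(=O)CCC(=C)CCO | intermediate
11 | ethyl 4-methylidene-6-[(1-phenyl-1H-tetrazol-5-yl)sulfanyl]hexanoate | CCOC(=O)CCC(=C)CCSc1nnnn1-c1ccccc1 | intermediate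
12 | ethyl 4-methylidene-6-[(1-phenyl-1H-tetrazol-5-yl)sulfonyl]hexanoate | CCOC(=O)CCC(=C)CCS(=O)(=O)c1nnnn1-c1ccccc1 | intermediate
13 | (2S)-2-methylbutan-1-ol | OC[C@@H](C)CC | starting material
14 | (2S)-2-methylbutanal | O=C[C@@H](C)CC | intermediate
15 | (4R)-4-benzyl-1,3-oxazolidin-2-one | O=C1N[C@H](Cc2ccccc2)CO1 | starting material
16 | (benzyloxy)acetyl chloride | O=C(Cl)COCc1ccccc1 | starting material
17 | N-lithio salt of 15 | [Li+].O=C1[N-][C@H](Cc2ccccc2)CO1 | intermediate
18 | (4R)-4-benzyl-3-[(benzyloxy)acetyl]-1,3-oxazolidin-2-one | O=C(COCc1ccccc1)N1[C@H](Cc2ccccc2)COC1=O | intermediate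
19 | (Z)-dibutylboron enolate of 18 | CCCCB(CCCC)O/C(=C\OCc1ccccc1)N1[C@H](Cc2ccccc2)COC1=O | intermediate
20 | (4R)-4-benzyl-3-[(2R,3S,4S)-2-(benzyloxy)-3-hydroxy-4-methylhexanoyl]-1,3-oxazolidin-2-one | O=C([C@H](OCc1ccccc1)[C@@H](O)[C@@H](C)CC)N1[C@H](Cc2ccccc2)COC1=O | intermediate
21 | 2-(trimethylsilyl)ethyl (2R,3S,4S)-2-(benzyloxy)-3-hydroxy-4-methylhexanoate | C[Si](C)(C)CCOC(=O)[C@H](OCc1ccccc1)[C@@H](O)[C@@H](C)CC | intermediate
22 | 2-(trimethylsilyl)ethyl (2R,3S,4S)-2,3-dihydroxy-4-methylhexanoate | C[Si](C)(C)CCOC(=O)[C@H](O)[C@@H](O)[C@@H](C)CC | intermediate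
23 | 2-(trimethylsilyl)ethyl (4R,5S)-5-[(2S)-butan-2-yl]-2,2-dimethyl-1,3-dioxolane-4-carboxylate | C[Si](C)(C)CCOC(=O)[C@H](O1)[C@@H](OC1(C)C)[C@@H](C)CC | intermediate
24 | lithium ester enolate of 23 (enolate geometry not defined) | [Li+].[O-]C(OCC[Si](C)(C)C)=C1OC(C)(C)O[C@H]1[C@@H](C)CC | intermediate
25 | 2-(trimethylsilyl)ethyl (4S,5S)-4-[(benzyloxy)methyl]-5-[(2S)-butan-2-yl]-2,2-dimethyl-1,3-dioxolane-4-carboxylate | c1ccccc1COC[C@@](O1)(C(=O)OCC[Si](C)(C)C)[C@@H](OC1(C)C)[C@@H](C)CC | intermediate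
26 | 2-(trimethylsilyl)ethyl (2S,3S,4S)-2-[(benzyloxy)methyl]-2,3-dihydroxy-4-methylhexanoate | c1ccccc1COC[C@@](O)(C(=O)OCC[Si](C)(C)C)[C@@H](O)[C@@H](C)CC | intermediate
27 | 2-(trimethylsilyl)ethyl (2S,3S,4S)-2-[(benzyloxy)methyl]-4-methyl-2,3-bis[(triethylsilyl)oxy]hexanoate | c1ccccc1COC[C@@](O[Si](CC)(CC)CC)(C(=O)OCC[Si](C)(C)C)[C@@H](O[Si](CC)(CC)CC)[C@@H](C)CC | intermediate
28 | 2-(trimethylsilyl)ethyl (2S,3S,4S)-2-(hydroxymethyl)-4-methyl-2,3-bis[(triethylsilyl)oxy]hexanoate | OC[C@@](O[Si](CC)(CC)CC)(C(=O)OCC[Si](C)(C)C)[C@@H](O[Si](CC)(CC)CC)[C@@H](C)CC | intermediate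
29 | 2-(trimethylsilyl)ethyl (2R,3S,4S)-2-formyl-4-methyl-2,3-bis[(triethylsilyl)oxy]hexanoate | O=C[C@@](O[Si](CC)(CC)CC)(C(=O)OCC[Si](C)(C)C)[C@@H](O[Si](CC)(CC)CC)[C@@H](C)CC | intermediate
30 | potassium α-sulfonyl carbanion of 12 | [K+].CCOC(=O)CCC(=C)C[CH-]S(=O)(=O)c1nnnn1-c1ccccc1 | intermediate
31 | 9-ethyl 1-[2-(trimethylsilyl)ethyl] (2S,3E)-6-methylidene-2-[(1S,2S)-2-methyl-1-(triethylsilyloxy)butyl]-2-(triethylsilyloxy)non-3-enedioate | CCOC(=O)CCC(=C)C/C=C/[C@@](O[Si](CC)(CC)CC)(C(=O)OCC[Si](C)(C)C)[C@@H](O[Si](CC)(CC)CC)[C@@H](C)CC | intermediate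
32 | (6E,8S)-4-methylidene-8-[(1S,2S)-2-methyl-1-(triethylsilyloxy)butyl]-9-oxo-8-(triethylsilyloxy)-9-[2-(trimethylsilyl)ethoxy]non-6-enoic acid | OC(=O)CCC(=C)C/C=C/[C@@](O[Si](CC)(CC)CC)(C(=O)OCC[Si](C)(C)C)[C@@H](O[Si](CC)(CC)CC)[C@@H](C)CC | intermediate
33 | 9-[(2R)-2-methyl-6-oxo-3,6-dihydro-2H-pyran-4-yl] 1-[2-(trimethylsilyl)ethyl] (2S,3E)-6-methylidene-2-[(1S,2S)-2-methyl-1-(triethylsilyloxy)butyl]-2-(triethylsilyloxy)non-3-enedioate (O-acyl enol ester) | C[C@@H]1CC(OC(=O)CCC(=C)C/C=C/[C@@](O[Si](CC)(CC)CC)(C(=O)OCC[Si](C)(C)C)[C@@H](O[Si](CC)(CC)CC)[C@@H](C)CC)=CC(=O)O1 | intermediate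
34 | 2-(trimethylsilyl)ethyl (2S,3E)-9-[(6R)-4-hydroxy-6-methyl-2-oxo-5,6-dihydro-2H-pyran-3-yl]-6-methylidene-2-[(1S,2S)-2-methyl-1-(triethylsilyloxy)butyl]-9-oxo-2-(triethylsilyloxy)non-3-enoate | C=C(C/C=C/[C@@](O[Si](CC)(CC)CC)(C(=O)OCC[Si](C)(C)C)[C@@H](O[Si](CC)(CC)CC)[C@@H](C)CC)CCC(=O)C1=C(O)C[C@@H](C)OC1=O | intermediate
35 | (2S,3E)-2-hydroxy-2-[(1S,2S)-1-hydroxy-2-methylbutyl]-9-[(6R)-4-hydroxy-6-methyl-2-oxo-5,6-dihydro-2H-pyran-3-yl]-6-methylidene-9-oxonon-3-enoic acid (CNP0129781.2) | C=C(C/C=C/[C@@](O)(C(=O)O)[C@@H](O)[C@@H](C)CC)CCC(=O)C1=C(O)C[C@@H](C)OC1=O | target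

Total step count: 22.
Longest linear sequence: 14 steps (13 to 35 through steps 8 and 10 to 22).

Steps most likely to fail

Step 14 (enolate alkylation that sets the quaternary centre). The enolate may open by β-elimination, or the facial selectivity may be too low. The fallback sets out from 21 and comes back at 26, and makes the centre by chelation-controlled addition to a ketone instead. Compound 21 is protected at the free hydroxyl with MeOCH2Cl/iPr2NEt to give 2-(trimethylsilyl)ethyl (2R,3S,4S)-2-(benzyloxy)-3-(methoxymethoxy)-4-methylhexanoate F1. Hydrogenolysis (H2, Pd/C, EtOAc) gives 2-(trimethylsilyl)ethyl (2R,3S,4S)-2-hydroxy-3-(methoxymethoxy)-4-methylhexanoate F2. Dess–Martin oxidation gives the α-keto ester 2-(trimethylsilyl)ethyl (3S,4S)-3-(methoxymethoxy)-4-methyl-2-oxohexanoate F3. BnOCH2MgCl (from benzyl chloromethyl ether and Mg) with MgBr2·OEt2 in CH2Cl2 at −78 °C adds to the ketone of the five-membered magnesium chelate (ketone oxygen and the neighbouring ether oxygen) from the side away from the sec-butyl group. This gives 2-(trimethylsilyl)ethyl (2S,3S,4S)-2-[(benzyloxy)methyl]-2-hydroxy-3-(methoxymethoxy)-4-methylhexanoate F4. HCl in MeOH at 40 °C removes the methoxymethyl group and gives 26.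

Step 19 (Julia–Kocienski olefination). The aldehyde is neopentyl-type, the β-alkoxide could pick up the neighbouring silyl group, and the carbanion could attack its own ester. The fallback sets out from 29 and comes back at 31, and builds the skipped diene by an alkenyl–allyl cross-coupling. Takai olefination of 29 (CrCl2, CHI3, THF, 0 °C) gives 2-(trimethylsilyl)ethyl (2S,3E)-4-iodo-2-[(1S,2S)-2-methyl-1-(triethylsilyloxy)butyl]-2-(triethylsilyloxy)but-3-enoate F5. Separately, the lithium enolate of ethyl acetate (LiN(iPr)2, THF, −78 °C) is alkylated with excess 3-chloro-2-(chloromethyl)prop-1-ene to give ethyl 4-(chloromethyl)pent-4-enoate F6. Zn dust/LiCl in THF turns it into [2-(3-ethoxy-3-oxopropyl)prop-2-en-1-yl]zinc chloride F7. Negishi coupling of F5 with F7 (Pd(PPh3)4, THF, rt) gives 31; the two ends of the 2-substituted allyl unit are equivalent, so no regioisomer can form.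

Step 21 (C-acylation of the lactone). The reaction may stop at enol ester 33 or give low conversion with the hindered, heavily silylated acid. The fallback sets out from 32 (with 1 as second component) and comes back at 34, and closes the pyranone ring last instead of acylating a preformed ring. Acid 32 is condensed with 2,2-dimethyl-1,3-dioxane-4,6-dione (N,N'-dicyclohexylcarbodiimide, 4-(dimethylamino)pyridine, CH2Cl2, 0 °C) to give 2-(trimethylsilyl)ethyl (2S,3E)-9-(2,2-dimethyl-4,6-dioxo-1,3-dioxan-5-ylidene)-9-hydroxy-6-methylidene-2-[(1S,2S)-2-methyl-1-(triethylsilyloxy)butyl]-2-(triethylsilyloxy)non-3-enoate F8. Heating F8 with 1 in toluene at 90 °C traps the acylketene and gives the β-keto ester 11-[(2R)-4-methoxy-4-oxobutan-2-yl] 1-[2-(trimethylsilyl)ethyl] (2S,3E)-6-methylidene-2-[(1S,2S)-2-methyl-1-(triethylsilyloxy)butyl]-9-oxo-2-(triethylsilyloxy)undec-3-enedioate F9. KOtBu in THF at 0 °C then effects a Dieckmann cyclisation of the active methylene onto the methyl ester and gives 34.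

Further compounds
F1 | step 14 | 2-(trimethylsilyl)ethyl (2R,3S,4S)-2-(benzyloxy)-3-(methoxymethoxy)-4-methylhexanoate | C[Si](C)(C)CCOC(=O)[C@H](OCc1ccccc1)[C@@H](OCOC)[C@@H](C)CC
F2 | step 14 | 2-(trimethylsilyl)ethyl (2R,3S,4S)-2-hydroxy-3-(methoxymethoxy)-4-methylhexanoate | C[Si](C)(C)CCOC(=O)[C@H](O)[C@@H](OCOC)[C@@H](C)CC
F3 | step 14 | 2-(trimethylsilyl)ethyl (3S,4S)-3-(methoxymethoxy)-4-methyl-2-oxohexanoate | C[Si](C)(C)CCOC(=O)C(=O)[C@@H](OCOC)[C@@H](C)CC
F4 | step 14 | 2-(trimethylsilyl)ethyl (2S,3S,4S)-2-[(benzyloxy)methyl]-2-hydroxy-3-(methoxymethoxy)-4-methylhexanoate | c1ccccc1COC[C@@](O)(C(=O)OCC[Si](C)(C)C)[C@@H](OCOC)[C@@H](C)CC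
F5 | step 19 | 2-(trimethylsilyl)ethyl (2S,3E)-4-iodo-2-[(1S,2S)-2-methyl-1-(triethylsilyloxy)butyl]-2-(triethylsilyloxy)but-3-enoate | I/C=C/[C@@](O[Si](CC)(CC)CC)(C(=O)OCC[Si](C)(C)C)[C@@H](O[Si](CC)(CC)CC)[C@@H](C)CC
F6 | step 19 | ethyl 4-(chloromethyl)pent-4-enoate | CCOC(=O)CCC(=C)CCl
F7 | step 19 | [2-(3-ethoxy-3-oxopropyl)prop-2-en-1-yl]zinc chloride | CCOC(=O)CCC(=C)C[Zn]Cl
F8 | step 21 | 2-(trimethylsilyl)ethyl (2S,3E)-9-(2,2-dimethyl-4,6-dioxo-1,3-dioxan-5-ylidene)-9-hydroxy-6-methylidene-2-[(1S,2S)-2-methyl-1-(triethylsilyloxy)butyl]-2-(triethylsilyloxy)non-3-enoate | CC1(C)OC(=O)C(=C(O)CCC(=C)C/C=C/[C@@](O[Si](CC)(CC)CC)(C(=O)OCC[Si](C)(C)C)[C@@H](O[Si](CC)(CC)CC)[C@@H](C)CC)C(=O)O1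
F9 | step 21 | 11-[(2R)-4-methoxy-4-oxobutan-2-yl] 1-[2-(trimethylsilyl)ethyl] (2S,3E)-6-methylidene-2-[(1S,2S)-2-methyl-1-(triethylsilyloxy)butyl]-9-oxo-2-(triethylsilyloxy)undec-3-enedioate | COC(=O)C[C@@H](C)OC(=O)CC(=O)CCC(=C)C/C=C/[C@@](O[Si](CC)(CC)CC)(C(=O)OCC[Si](C)(C)C)[C@@H](O[Si](CC)(CC)CC)[C@@H](C)CC
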